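## Analysis of the target

Target 10 is numbered as follows: ring A is the cyclohexa-2,5-dienone (C1 carbonyl, C2 allyl-bearing, C3–H, C4 quaternary, C5 methoxy-bearing, C6–H), C8 is the methine on C4, C9 its methyl group, and C7 the methylene that carries ring B (3,4-dimethoxyphenyl). Ring A is a cross-conjugated dienone and also a vinylogous ester (C5–OMe, C6, C1=O). It is joined to the rest by one bond only, C4–C8, so 10 is an open-chain neolignan built from two C6–C3 units. The two stereocentres are vicinal and both R: C4 (OMe, C8, C3, C5) and C8 (H, C9, C7, C4). No ring ties them together, and the two carbon arms on C8 (CH3 and CH2Ar) are almost equal in size, so C8 cannot steer a reagent to one face of ring A by bulk alone. The sensitive points are the doubly allylic tertiary ether at C4 (dienone–phenol shift under acid, aromatisation under reduction), the terminal allyl group (no late hydrogenation or hydrometalation) and the electron-rich ring B. A cation at C7 cannot be tolerated once C4–C8 exists, because C6 and the oxygen on C5 each lie one five-membered ring away and would close carbocyclic or hydrobenzofuran skeletons. The feature that invites the strategy is C4 of ring A. It bears OMe, is flanked by C3=C2 and C5=C6 and lies para to C1=O, so it stands at the oxidation level of a p-quinone monoketal carbon. Removing C8 leaves the O-methylated quinone cation that the presumed biosynthesis attacks with C8 of a phenylpropanoid; in line with this, C22H28O5 is the sum of phenol 4 and allylarene 6. The hard part is therefore one bond, C4–C8, made with control of the site on ring A, of the configuration at C8 and of the face of C4.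

## Retrosynthetic reasoning

**C4–C8 (10 ⇒ 9 + 8).** This is the only bond between the two halves, and both stereocentres lie on it. Cutting it with the biosynthetic polarity gives the oxocarbenium ion 9 (C4 electrophilic) and a C8 carbanion equivalent of fixed configuration, the boronate complex 8. The gain is large: 9 comes from an achiral ketal, 8 carries a single stereocentre, and the coupling product is already 10, with no functional group left to adjust on the sensitive dienone. The forward reaction has four tasks.
- Deliver the secondary alkyl group to C4 and not to C2 or C6.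
- Invert C8 cleanly.
- Choose one face of C4.
- Be irreversible without ever placing charge on C7.

**9 ⇒ 5 and 8 ⇒ 7.** Ion 9 is ketal 5 minus one of its two enantiotopic methoxy groups, removed by a silyl Lewis acid. Complex 8 is boronic ester 7 plus an electron-poor aryl anion. Both are made in the flask, so the isolated partners are stable, neutral compounds.

**C4–O (5 ⇒ 4).** Oxidative ketalisation of phenol 4 puts the second methoxy group on C4. The dearomatisation is done here because C4 then carries two equal groups and no stereochemical question arises.

**C2–allyl (4 ⇒ 3 ⇒ 2 ⇒ 1).** The allyl group next to the phenol oxygen is the retron of a [3,3] shift. Ether 2 rearranges through dienone 3, and 2 is the O-allyl derivative of commercial phenol 1. The allyl group enters before any step that could harm it.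

**C8–B (7 ⇒ 6).** Branched addition of boron and hydrogen across the terminal alkene of commercial 6 makes C9 the methyl group and sets C8 under catalyst control. Both halves of 10 thus come from simple phenylpropanoid-type arenes.

## Alternatives that were turned down

Alternative 1: the textbook cut, C4–OMe. The forward key step is oxidative dearomatisation of phenol A1 with a trivalent iodine oxidant in methanol.
- In A1, A(1,3) strain with C5–OMe places C8–H in the plane of ring A. The two faces then differ only by CH3 against CH2Ar, and solvent attacks a flat cation with no organising element, so the hardest stereocentre is left to chance.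
- Ring B lies close enough to C4 to compete as an internal carbon nucleophile for the cation derived from A1.
- C8 of A1 has to be set (for example by hydrogenation of a stilbene-type alkene) before the allyl group may enter. About seven steps are therefore spent to reach a point where C4 is still open.

Alternative 2: cut C4–C8 and use C7–O as a temporary bond. The forward key step is a biomimetic formal [3+2] union of cation 9 with styrene A2 to give hydrobenzofuranone A3. Reductive cleavage of the benzylic C7–O bond would then give vinylogous acid A4, followed by O-methylation.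
- Attack of a neutral π-nucleophile on C4 is reversible, so the system drains to adducts bonded at C2.
- Both partners are achiral, so there is no source of absolute configuration.
- Opening A3 by ionisation regenerates the C7 cation next to the nucleophilic C6.
- A4 is ambident and its less hindered oxygen (on C1) should react first, giving enol ether A5 instead of 10.
- Three extra steps follow the key step.

Alternative 3: cut C4–C8 with C4 as a carbonyl carbon. The forward key step is 1,2-addition of secondary alkyllithium A6 to quinone A7 to give quinol A8, then O-methylation.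
- A7 is a strong one-electron and hydride acceptor, while A6 is a strong reductant with β-hydrogens. Electron transfer (which planarises C8) and β-hydride reduction should outrun addition.
- A6 keeps its configuration only at very low temperature.
- A neutral carbonyl offers no cationic π face for ring B to stack on, so the face of C4 is not controlled.
- The hindered tertiary alkoxide needs a further alkylation.

Key step: step 5

Assumption: in step 4 the antipode of the chiral carbene ligand is the one that delivers boron to the face of 6 giving (S)-7; both antipodes are accessible.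

## Route

Step 1
Reactants: 1 3,4-dimethoxyphenol
Product: 2 4-(allyloxy)-1,2-dimethoxybenzene
Conditions: allyl bromide, K2CO3, acetone, reflux
Reagents that add atoms: allyl bromide (C=CCBr)
Why: Williamson ether synthesis; the phenoxide of 1 displaces bromide from the primary allylic halide, and no other nucleophilic site is present.

Step 2
Reactants: 2 4-(allyloxy)-1,2-dimethoxybenzene
Product: 4 2-allyl-4,5-dimethoxyphenol, via 6-allyl-3,4-dimethoxycyclohexa-2,4-dienone 3 (not isolated)
Conditions: N,N-diethylaniline, 200 °C
Reagents that add atoms: none
Why: Aromatic Claisen rearrangement ([3,3] shift) followed by tautomerisation of 3; the allyl group should migrate to the free ortho carbon para to a methoxy group and not to the ortho carbon squeezed between the ether oxygen and OMe, and the stereocentre of 3 is lost on enolisation.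

Step 3
Reactants: 4 2-allyl-4,5-dimethoxyphenol
Product: 5 2-allyl-4,4,5-trimethoxycyclohexa-2,5-dien-1-one
Conditions: PhI(OAc)2, MeOH, 0 °C
Reagents that add atoms: methanol (CO)
Why: Oxidative dearomatisation of a p-methoxyphenol with a trivalent iodine reagent; methanol adds at C4, where the resident OMe stabilises the charge, to give the p-quinone monoketal. C4 carries two equal groups, so no stereocentre arises, and the allyl group is inert to the oxidant at 0 °C.

Step 4
Reactants: 6 4-allyl-1,2-dimethoxybenzene (methyleugenol)
Product: 7 (S)-2-[1-(3,4-dimethoxyphenyl)propan-2-yl]-4,4,5,5-tetramethyl-1,3,2-dioxaborolane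
Conditions: B2pin2, MeOH, CuCl (cat.), bulky C2-symmetric chiral NHC·HCl (cat.), NaOtBu (cat.), THF, rt
Reagents that add atoms: bis(pinacolato)diboron (CC1(C)OB(OC1(C)C)B1OC(C)(C)C(C)(C)O1)
Why: Copper-catalysed enantioselective Markovnikov protoboration of a terminal alkene; the bulky ligand on monovalent copper places copper on the terminal carbon and boron on C8, the face of the alkene is chosen by the ligand in the borylcupration, and methanol protonates the C9–Cu bond to give the methyl group.

Step 5
Reactants: 5 2-allyl-4,4,5-trimethoxycyclohexa-2,5-dien-1-one; 7 (S)-2-[1-(3,4-dimethoxyphenyl)propan-2-yl]-4,4,5,5-tetramethyl-1,3,2-dioxaborolane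
Product: 10 (4R)-2-allyl-4-[(2R)-1-(3,4-dimethoxyphenyl)propan-2-yl]-4,5-dimethoxycyclohexa-2,5-dien-1-one, via lithium aryl boronate complex 8 (not isolated), via O-methylquinone oxocarbenium triflate 9 (not isolated)
Conditions: a) 1-bromo-3,5-bis(trifluoromethyl)benzene, n-BuLi, Et2O, −78 °C, then 7; b) 5, TMSOTf, CH2Cl2, −78 °C; c) a into b, −78 to −40 °C; aq NaHCO3
Reagents that add atoms: none
Why: Proposed new method: stereoinvertive SE2 alkylation of a quinone-monoketal-derived oxocarbenium ion by a chiral secondary alkyl boronate complex, the closest known reaction type being the invertive coupling of aryl-activated secondary boronic ester ate complexes with carbenium-type electrophiles (tropylium, benzhydrylium and N-acylpyridinium ions). The silyl triflate removes one of the two enantiotopic methoxy groups of achiral 5 and gives 9, whose charge and LUMO are centred on C4, while addition of the aryllithium to 7 gives 8, whose C8–B bond is the most nucleophilic σ bond present. C8 attacks C4 with its back lobe while boron leaves as the neutral aryl boronic ester, so C8 is inverted, (S)-7 gives 8R, the step is irreversible and C7 never carries charge, which shuts off the closures onto C6 and onto the oxygen on C5. No ring is closed. Site selectivity: C4 is the oxocarbenium carbon and carries only a flat OMe, C2 is shielded by the sp3 arm of the allyl group and C6 is the electron-rich β-carbon of the C5 enol ether, and since the attack cannot revert the kinetic C4 adduct should be kept. Face selectivity at C4: with boron pointing away, the three other groups on C8 mesh with OMe, C3 and C5 around C4, the CH2Ar arm should lie over ring A so that donor ring B stacks on the cationic π face, H should take the slot beside C5–OMe and CH3 the slot beside C3–H, and this like-combination pairs 8R with 4R. The electron-poor aryl group on boron raises the oxidation potential of 8 and is itself a poor nucleophile, which should hold back single-electron transfer to 9 and aryl transfer. The allyl group, the vinylogous ester and ring B are far weaker nucleophiles than 8 and should survive at −78 °C.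

## Compound list

1 | 3,4-dimethoxyphenol | COc1ccc(O)cc1OC | starting material
2 | 4-(allyloxy)-1,2-dimethoxybenzene | C=CCOc1ccc(OC)c(OC)c1 | intermediate
3 | 6-allyl-3,4-dimethoxycyclohexa-2,4-dien-1-one (racemic, not isolated) | C=CCC1C=C(OC)C(OC)=CC1=O | intermediate
4 | 2-allyl-4,5-dimethoxyphenol | C=CCc1cc(OC)c(OC)cc1O | intermediate
5 | 2-allyl-4,4,5-trimethoxycyclohexa-2,5-dien-1-one | C=CCC1=CC(OC)(OC)C(OC)=CC1=O | intermediate
6 | 4-allyl-1,2-dimethoxybenzene (methyleugenol) | C=CCc1ccc(OC)c(OC)c1 | starting material
7 | (S)-2-[1-(3,4-dimethoxyphenyl)propan-2-yl]-4,4,5,5-tetramethyl-1,3,2-dioxaborolane | C[C@@H](Cc1ccc(OC)c(OC)c1)B1OC(C)(C)C(C)(C)O1 | intermediate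
8 | lithium (S)-2-[3,5-bis(trifluoromethyl)phenyl]-2-[1-(3,4-dimethoxyphenyl)propan-2-yl]-4,4,5,5-tetramethyl-1,3,2-dioxaborolan-2-uide (not isolated) | [Li+].C[C@@H](Cc1ccc(OC)c(OC)c1)[B-]1(c2cc(C(F)(F)F)cc(C(F)(F)F)c2)OC(C)(C)C(C)(C)O1 | intermediate
9 | (5-allyl-2-methoxy-4-oxocyclohexa-2,5-dien-1-ylidene)(methyl)oxonium triflate (not isolated) | C=CCC1=CC(=[O+]C)C(OC)=CC1=O.[O-]S(=O)(=O)C(F)(F)F | intermediate
10 | (4R)-2-allyl-4-[(2R)-1-(3,4-dimethoxyphenyl)propan-2-yl]-4,5-dimethoxycyclohexa-2,5-dien-1-one | C=CCC1=C[C@](OC)([C@H](C)Cc2ccc(OC)c(OC)c2)C(OC)=CC1=O | target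

## Step count and least certain steps

Total step count: 5. Longest linear sequence: 4 (steps 1, 2, 3, 5).

**Step 5 (key step, proposed new method).** Three processes are most likely to go wrong.
- Electron transfer from 8 to the strongly oxidising 9 ahead of bond formation, which would planarise C8 and merely reduce the cation.
- Attack at C2 or C6 instead of C4.
- Weak discrimination between the two faces of C4 if the stacking of ring B on ring A is not decisive.

The fallback uses known chemistry, sets out from 6 and comes back at 10. Protoboration of 6 with the mirror-image ligand gives (R)-2-[1-(3,4-dimethoxyphenyl)propan-2-yl]-4,4,5,5-tetramethyl-1,3,2-dioxaborolane F1. F1 is added to the dianion of 4-bromo-3-methoxyphenol (MeLi, then t-BuLi), and the phenolate oxygen of the boronate is activated (for example with Ph3BiF2). 1,2-Shift with retention and rearomatisation then give (R)-4-[1-(3,4-dimethoxyphenyl)propan-2-yl]-3-methoxyphenol F2. NBS brominates ortho to OH and para to OMe to give (R)-2-bromo-4-[1-(3,4-dimethoxyphenyl)propan-2-yl]-5-methoxyphenol F3. Suzuki–Miyaura allylation (allylboronic acid pinacol ester, Pd(PPh3)4, CsF) gives (R)-2-allyl-4-[1-(3,4-dimethoxyphenyl)propan-2-yl]-5-methoxyphenol F4. Oxidative dearomatisation follows, either with PhI(OAc)2 in MeOH or with a chiral aryl iodide and mCPBA as a catalytic trivalent iodine system to override the weak substrate bias. It gives 10, to be separated from (4S)-2-allyl-4-[(2R)-1-(3,4-dimethoxyphenyl)propan-2-yl]-4,5-dimethoxycyclohexa-2,5-dien-1-one F5.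

**Step 4.** Most likely to go wrong are borylcupration with boron on the terminal carbon, incomplete face discrimination (C8 carries only H and a slim CH2Ar arm), and copper-mediated drift of the double bond into conjugation.

The fallback replaces asymmetric catalysis on the alkene by a resolved epoxide and a stereoretentive metalation. It sets out from 6 and comes back at 7. mCPBA gives racemic 2-(3,4-dimethoxybenzyl)oxirane F6. Hydrolytic kinetic resolution, with the antipode of (salen)Co(OAc) (trivalent cobalt) that hydrolyses the R epoxide, leaves (S)-2-(3,4-dimethoxybenzyl)oxirane F7. LiBHEt3 opens the terminal carbon to give (R)-1-(3,4-dimethoxyphenyl)propan-2-ol F8. An Appel reaction (I2, PPh3, imidazole) inverts C8 to (S)-4-(2-iodopropyl)-1,2-dimethoxybenzene F9. Iodine–lithium exchange (t-BuLi, −100 °C) with retention gives (S)-1-(3,4-dimethoxyphenyl)propan-2-yllithium F10, which is trapped at once with i-PrOBpin to give 7.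

**Step 2.** Most likely to go wrong are partial migration to the hindered ortho carbon and thermal isomerisation or cyclisation of the allylphenol at 200 °C.

The fallback replaces the sigmatropic shift by a cross-coupling. It sets out from 1 and comes back at 4. NBS brominates the free ortho position para to OMe to give 2-bromo-4,5-dimethoxyphenol F11. Suzuki–Miyaura allylation (allylboronic acid pinacol ester, Pd(PPh3)4, CsF) then gives 4.

**Step 3.** Most likely to go wrong is loss of the ketal by hydrolysis to the quinone through adventitious water and the acetic acid released, during reaction or on silica.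

The fallback reaches 5 from the bisketal side. It sets out from 4 and comes back at 5. O-Methylation (MeI, K2CO3) gives 1-allyl-2,4,5-trimethoxybenzene F12. Anodic oxidation (Pt anode, KOH, MeOH) gives 1-allyl-3,3,4,6,6-pentamethoxycyclohexa-1,4-diene F13. Mild aqueous acid then hydrolyses only the ketal whose ionisation is assisted by C5–OMe (the one at C1), giving 5.

## Further compounds

F1 | step 5 | (R)-2-[1-(3,4-dimethoxyphenyl)propan-2-yl]-4,4,5,5-tetramethyl-1,3,2-dioxaborolane | C[C@H](Cc1ccc(OC)c(OC)c1)B1OC(C)(C)C(C)(C)O1
F2 | step 5 | (R)-4-[1-(3,4-dimethoxyphenyl)propan-2-yl]-3-methoxyphenol | C[C@H](Cc1ccc(OC)c(OC)c1)c1ccc(O)cc1OC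
F3 | step 5 | (R)-2-bromo-4-[1-(3,4-dimethoxyphenyl)propan-2-yl]-5-methoxyphenol | C[C@H](Cc1ccc(OC)c(OC)c1)c1cc(Br)c(O)cc1OC
F4 | step 5 | (R)-2-allyl-4-[1-(3,4-dimethoxyphenyl)propan-2-yl]-5-methoxyphenol | C=CCc1cc([C@H](C)Cc2ccc(OC)c(OC)c2)c(OC)cc1O
F5 | step 5 | (4S)-2-allyl-4-[(2R)-1-(3,4-dimethoxyphenyl)propan-2-yl]-4,5-dimethoxycyclohexa-2,5-dien-1-one | C=CCC1=C[C@@](OC)([C@H](C)Cc2ccc(OC)c(OC)c2)C(OC)=CC1=O
F6 | step 4 | 2-(3,4-dimethoxybenzyl)oxirane (racemic) | COc1ccc(CC2CO2)cc1OC
F7 | step 4 | (S)-2-(3,4-dimethoxybenzyl)oxirane | C1O[C@H]1Cc1ccc(OC)c(OC)c1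
F8 | step 4 | (R)-1-(3,4-dimethoxyphenyl)propan-2-ol | C[C@@H](O)Cc1ccc(OC)c(OC)c1
F9 | step 4 | (S)-4-(2-iodopropyl)-1,2-dimethoxybenzene | C[C@H](I)Cc1ccc(OC)c(OC)c1
F10 | step 4 | (S)-1-(3,4-dimethoxyphenyl)propan-2-yllithium | C[C@H]([Li])Cc1ccc(OC)c(OC)c1
F11 | step 2 | 2-bromo-4,5-dimethoxyphenol | COc1cc(O)c(Br)cc1OC
F12 | step 3 | 1-allyl-2,4,5-trimethoxybenzene | C=CCc1cc(OC)c(OC)cc1OC
F13 | step 3 | 1-allyl-3,3,4,6,6-pentamethoxycyclohexa-1,4-diene | C=CCC1=CC(OC)(OC)C(OC)=CC1(OC)OC
A1 | alternative 1 | (R)-2-allyl-4-[1-(3,4-dimethoxyphenyl)propan-2-yl]-5-methoxyphenol | C=CCc1cc([C@H](C)Cc2ccc(OC)c(OC)c2)c(OC)cc1O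
A2 | alternative 2 | (E)-1,2-dimethoxy-4-(prop-1-enyl)benzene | C/C=C/c1ccc(OC)c(OC)c1
A3 | alternative 2 | (2S,3R,3aS)-5-allyl-2-(3,4-dimethoxyphenyl)-3a-methoxy-3-methyl-3,3a-dihydrobenzofuran-6(2H)-one | C=CCC1=C[C@]2(OC)[C@H](C)[C@@H](c3ccc(OC)c(OC)c3)OC2=CC1=O
A4 | alternative 2 | (4R)-2-allyl-4-[(2R)-1-(3,4-dimethoxyphenyl)propan-2-yl]-5-hydroxy-4-methoxycyclohexa-2,5-dien-1-one | C=CCC1=C[C@](OC)([C@H](C)Cc2ccc(OC)c(OC)c2)C(O)=CC1=O
A5 | alternative 2 | (6R)-4-allyl-6-[(2R)-1-(3,4-dimethoxyphenyl)propan-2-yl]-3,6-dimethoxycyclohexa-2,4-dien-1-one | C=CCC1=C[C@](OC)([C@H](C)Cc2ccc(OC)c(OC)c2)C(=O)C=C1OC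
A6 | alternative 3 | (R)-1-(3,4-dimethoxyphenyl)propan-2-yllithium | [Li][C@H](C)Cc1ccc(OC)c(OC)c1
A7 | alternative 3 | 2-allyl-5-methoxy-1,4-benzoquinone | C=CCC1=CC(=O)C(OC)=CC1=O
A8 | alternative 3 | (4R)-2-allyl-4-[(2R)-1-(3,4-dimethoxyphenyl)propan-2-yl]-4-hydroxy-5-methoxycyclohexa-2,5-dien-1-one | C=CCC1=C[C@](O)([C@H](C)Cc2ccc(OC)c(OC)c2)C(OC)=CC1=O
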